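The C4, C5, C6 tribromide on the benzene ring is traced back to one amino group at C5 of an oxindole. In that carrier the five-membered ring is switched off (C3 is a CH2, C2 a lactam carbonyl), so the benzene ring behaves as a para-substituted aniline. The C5 amine then sends two bromines to its flanking carbons C4 and C6 in a single operation, and the amine itself later becomes the C5 bromine. The precursor is simply 5-aminooxindole, made by reducing the nitro compound. The lactam is finally converted into the C2–Br indole, whose only free pyrrole carbon, C3, accepts the methylsulfanyl group.

Key step: step 2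

Remark on the chemistry: the target is achiral and has no stereocentre, so no step has to set or keep configuration.

Step 1
Reactants: 1 5-nitro-1,3-dihydro-2H-indol-2-one (5-nitrooxindole)
Product: 2 5-amino-1,3-dihydro-2H-indol-2-one (5-aminooxindole)
Conditions: H2 (1 atm), Pd/C (10 wt% Pd), MeOH–THF 1:1, rt; filtered under N2 and used at once
Reagents that add atoms: none
Why: Catalytic hydrogenation of an aromatic nitro group over palladium should stop at the aniline, since the lactam, the C3 methylene and the still halogen-free ring offer nothing else that is reduced at 1 atm and room temperature.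

Step 2
Reactants: 2 5-amino-1,3-dihydro-2H-indol-2-one
Product: 3 5-amino-4,6-dibromo-1,3-dihydro-2H-indol-2-one
Conditions: NBS (2.05 equiv, portionwise), DMF, −10 → 0 °C, dark; aq Na2S2O3
Reagents that add atoms: N-bromosuccinimide, O=C1CCC(=O)N1Br
Why: Electrophilic aromatic substitution: NBS transfers electrophilic bromine to C4 and then to C6, each attack giving an arenium ion whose positive charge sits on C5 and is taken up by the amino lone pair before a proton is lost. The closest known reaction type is the ortho,ortho-dibromination of para-substituted anilines with NBS in DMF. No ring is closed and no stereocentre is formed. The selectivity needed is C4 and C6 over C7, C3 and the nitrogens, and the substrate supplies it: the C5 amine is the strongest donor and C4 and C6 are its only ortho carbons, whereas the lactam nitrogen is a weaker anilide-type donor whose para carbon C5 is occupied and whose ortho carbon C7 is meta to the amine. C3 is an amide CH2 that can react only through its enol, which is slow in neutral DMF at or below 0 °C in the dark, and the charge of 2.05 equiv leaves no bromine for a third substitution.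

Step 3
Reactants: 3 5-amino-4,6-dibromo-1,3-dihydro-2H-indol-2-one
Product: 5 4,5,6-tribromo-1,3-dihydro-2H-indol-2-one, via 4,6-dibromo-2-oxoindoline-5-diazonium bromide 4 (not isolated)
Conditions: CuBr2 (1.2 equiv), t-BuONO (1.2 equiv, slow addition), MeCN, 0 °C → rt
Reagents that add atoms: copper dibromide, [Cu+2].[Br-].[Br-]
Why: Aprotic Sandmeyer bromination, a standard exchange for weakly basic 2,6-dibromoanilines: the nitrite ester diazotizes the amine, electron transfer from copper releases N2, and the C5 aryl radical takes bromine from CuBr2, while slow nitrite addition at 0 °C should keep the far less nucleophilic C3 methylene from being nitrosated.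

Step 4
Reactants: 5 4,5,6-tribromo-1,3-dihydro-2H-indol-2-one
Product: 6 2,4,5,6-tetrabromo-1H-indole
Conditions: POBr3 (2.0 equiv), imidazole (1.2 equiv), ClCH2CH2Cl, 80 °C; ice-water; used promptly
Reagents that add atoms: phosphorus oxybromide, O=P(Br)(Br)Br
Why: Dehydrative bromination of a lactam (Vilsmeier-type activation), the usual way from oxindoles to 2-bromoindoles: O-phosphorylation, addition–elimination by bromide at C2 and tautomerization of the 2-bromo-3H-indole give the aromatic 1H-indole, with imidazole buffering the acid that could couple two molecules through the free C3 and with the three aryl bromides inert.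

Step 5
Reactants: 6 2,4,5,6-tetrabromo-1H-indole; 7 S-methyl methanethiosulfonate
Product: 9 2,4,5,6-tetrabromo-3-(methylsulfanyl)-1H-indole (target), via sodium 2,4,5,6-tetrabromoindol-1-ide 8 (not isolated)
Conditions: NaH (1.1 equiv), DMF, 0 °C; then 7 (1.05 equiv), 0 °C → rt; aq NH4Cl
Reagents that add atoms: none
Why: C3 sulfenylation of an indolyl anion with a thiosulfonate, a known reaction type for indoles: the ambident anion 8 attacks the divalent sulfur of 7 through C3, the only pyrrole carbon still bearing hydrogen, the 3H-indole formed tautomerizes to the 1H-indole, and the methanesulfinate released is too weak a nucleophile to touch the C2–Br bond.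

Compound list
1 | 5-nitro-1,3-dihydro-2H-indol-2-one | O=C1Cc2cc(ccc2N1)[N+](=O)[O-] | starting material
2 | 5-amino-1,3-dihydro-2H-indol-2-one | O=C1Cc2cc(N)ccc2N1 | intermediate
3 | 5-amino-4,6-dibromo-1,3-dihydro-2H-indol-2-one | O=C1Cc2c(Br)c(N)c(Br)cc2N1 | intermediate
4 | 4,6-dibromo-2-oxoindoline-5-diazonium bromide | O=C1Cc2c(Br)c([N+]#N)c(Br)cc2N1.[Br-] | intermediate
5 | 4,5,6-tribromo-1,3-dihydro-2H-indol-2-one | O=C1Cc2c(Br)c(Br)c(Br)cc2N1 | intermediate
6 | 2,4,5,6-tetrabromo-1H-indole | Brc1cc2c(Br)c(Br)c(Br)cc2[nH]1 | intermediate
7 | S-methyl methanethiosulfonate | CS(=O)(=O)SC | starting material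
8 | sodium 2,4,5,6-tetrabromoindol-1-ide | [Na+].Brc1cc2c(Br)c(Br)c(Br)cc2[n-]1 | intermediate
9 | 2,4,5,6-tetrabromo-3-(methylsulfanyl)-1H-indole | CSc1c(Br)[nH]c2cc(Br)c(Br)c(Br)c12 | target

Total step count: 5. Longest linear sequence: 5 steps (1 → 2 → 3 → 5 → 6 → 9).

Steps most likely to fail

Step 2 (key step). What may go wrong: loss of site control once the ring is partly brominated, with bromine entering the enolizable C3 methylene through the lactam enol alongside the second ring bromination, so that the mixture cannot be driven to one product. The fallback over-brominates on purpose and then trims. Setting out from 2, an excess of NBS (4.2 equiv, MeCN, 0 °C → rt) should fill C4, C6 and both C3 positions and give 5-amino-3,3,4,6-tetrabromo-1,3-dihydro-2H-indol-2-one F1. Zinc dust in AcOH at rt should then remove only the two bromines α to the carbonyl (reductive dehalogenation; aryl bromides persist), and the route is rejoined at 3.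

Step 3. What may go wrong: nitrosation or copper-mediated bromination at the C3 methylene competing with diazotization of the weakly basic amine, and hydrogen capture by the aryl radical in place of bromine transfer. The fallback replaces the one-pot radical process by a two-stage route through an isolated salt. Setting out from 3, NOBF4 (1.05 equiv) in MeCN at −30 °C followed by Et2O should precipitate 4,6-dibromo-2-oxoindoline-5-diazonium tetrafluoroborate F2, free of nitrosating agent. The salt is then given bromide from KBr under copper catalysis (CuBr and CuBr2, 10 mol % each, 1,10-phenanthroline, MeCN, 20 °C), and the route is rejoined at 5.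

Step 4. What may go wrong: acid-promoted self-condensation of the product, whose C3 is unsubstituted, with its own 3H-indolium form (oligomer formation), or stalling at the phosphorylated lactam. The fallback puts the sulfur on C3 before the ring is aromatized. Setting out from 5, the lactam dianion (LiN(SiMe3)2, 2.2 equiv, THF, −78 °C) is sulfenylated with 7 (0.95 equiv) to racemic 4,5,6-tribromo-3-(methylsulfanyl)-1,3-dihydro-2H-indol-2-one F3 (enolate sulfenylation; the deficit of 7 holds back a second sulfenylation). F3 is then treated with POBr3 and imidazole in ClCH2CH2Cl at 80 °C, where the C3 substituent blocks the condensation site, and the route is rejoined at the target 9. The C3 stereocentre of F3 disappears on aromatization, so its configuration is of no consequence.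

Further compounds
F1 | step 2 | 5-amino-3,3,4,6-tetrabromo-1,3-dihydro-2H-indol-2-one | O=C1Nc2cc(Br)c(N)c(Br)c2C1(Br)Br
F2 | step 3 | 4,6-dibromo-2-oxoindoline-5-diazonium tetrafluoroborate | O=C1Cc2c(Br)c([N+]#N)c(Br)cc2N1.F[B-](F)(F)F
F3 | step 4 | 4,5,6-tribromo-3-(methylsulfanyl)-1,3-dihydro-2H-indol-2-one (racemic) | CSC1C(=O)Nc2cc(Br)c(Br)c(Br)c12
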